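The tetrahydrofuran (O1, C2, C3 with the vanillyl CH2, C4 with the carbinol side chain, C5) is traced back to a γ-lactone, and that lactone to a four-membered ketone. The feature used is that C4 is flanked by two ring CH2 carbons, C3 (before benzylation) and C5. These are the two methylene carbons of a 3-substituted cyclobutanone whose carbonyl carbon becomes C2. One catalytic asymmetric Baeyer–Villiger oxidation inserts oxygen between the carbonyl carbon and C5, expands the ring to the lactone and fixes C4. The precursor is a cyclobutanone carrying at its 3-position an (R)-aryl(silyloxy)methyl group, with the phenol as its benzyl ether.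

Key step: step 6

Remarks and assumptions
- The target is the trans-(3R,4R) tetrahydrofuran with an (R)-configured carbinol carbon; ketone 9 and lactone 11 carry the same carbinol configuration, and 11 is (4R).
- The carbinol centre is in place before the ring expansion, so the two ring CH2 groups of 9 are diastereotopic, not enantiotopic. Step 6 is therefore a catalyst-controlled group selection in a chiral substrate.
- It is assumed that one antipode of the N,N'-dioxide ligand (both are accessible) is matched with the (R)-carbinol centre and steers migration of the pro-R CH2; it is to be found in a short screen.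
- The cyclobutanone carbonyl is carried as an exocyclic methylene until the carbinol is set and protected. The carbinol centre then comes from hydrogenation of an aryl secondary-alkyl ketone, a well-behaved substrate class.

Step 1
Reactants: 1 4-bromo-2-methoxyphenol
Product: 2 1-(benzyloxy)-4-bromo-2-methoxybenzene
Conditions: BnBr, K2CO3, DMF, rt
Reagents that add atoms: benzyl bromide, BrCc1ccccc1
Why: Williamson ether synthesis: the phenoxide formed with K2CO3 is O-alkylated by benzyl bromide in an SN2 reaction while the aryl bromide is inert; no stereocentre is formed.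

Step 2
Reactants: 2 1-(benzyloxy)-4-bromo-2-methoxybenzene; 3 3-methylenecyclobutane-1-carbonitrile
Product: 6 [4-(benzyloxy)-3-methoxyphenyl](3-methylenecyclobutyl)methanone, via arylmagnesium bromide 4 (not isolated), via magnesium ketiminate 5 (not isolated)
Conditions: Mg, THF, 45 °C; then 3, CuBr (2 mol %), THF, reflux; then 1 M aq. HCl, 0 °C → rt
Reagents that add atoms: water, O
Why: Grignard addition to a nitrile: the arylmagnesium bromide adds once to C≡N and stops at the magnesium ketiminate, which cannot take up a second equivalent, so acid hydrolysis should give the ketone while the exocyclic alkene and the benzyl ether stay untouched; no stereocentre is formed.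

Step 3
Reactants: 6 [4-(benzyloxy)-3-methoxyphenyl](3-methylenecyclobutyl)methanone
Product: 7 (R)-[4-(benzyloxy)-3-methoxyphenyl](3-methylenecyclobutyl)methanol
Conditions: RuCl2[(S)-xylbinap][(S)-daipen] (0.5 mol %), KOtBu (2 mol %), H2 (8 atm), iPrOH, 25 °C
Reagents that add atoms: none
Why: Noyori asymmetric hydrogenation of an aryl alkyl ketone with a BINAP/diamine complex of divalent ruthenium: the outer-sphere transfer of hydride and proton is specific for C=O, so the isolated C=C and the benzyl ether should survive, and the (S,S)-configured catalyst is expected to tell aryl from secondary alkyl as it does for other aryl sec-alkyl ketones and so to set the (R)-carbinol centre.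

Step 4
Reactants: 7 (R)-[4-(benzyloxy)-3-methoxyphenyl](3-methylenecyclobutyl)methanol
Product: 8 tert-butyl{(R)-[4-(benzyloxy)-3-methoxyphenyl](3-methylenecyclobutyl)methoxy}dimethylsilane
Conditions: TBSCl, imidazole, DMF, rt
Reagents that add atoms: tert-butyldimethylsilyl chloride, CC(C)(C)[Si](C)(C)Cl
Why: Imidazole-promoted silyl ether formation caps the secondary benzylic alcohol without touching its C–O bond, so the (R) configuration is kept, and the bulky silyl group later keeps this oxygen out of the enolate, hydride and Mitsunobu steps.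

Step 5
Reactants: 8 tert-butyl{(R)-[4-(benzyloxy)-3-methoxyphenyl](3-methylenecyclobutyl)methoxy}dimethylsilane
Product: 9 3-{(R)-[4-(benzyloxy)-3-methoxyphenyl][(tert-butyldimethylsilyl)oxy]methyl}cyclobutan-1-one
Conditions: K2OsO4·2H2O (2 mol %), NaIO4, 2,6-lutidine, dioxane/H2O (3:1), rt
Reagents that add atoms: sodium periodate, [Na+].[O-]I(=O)(=O)=O (terminal oxygen source, relayed by the osmium catalyst)
Why: Lemieux–Johnson oxidation: osmium-catalysed dihydroxylation of the only alkene and periodate cleavage of the resulting 1,2-diol in the same flask should unmask the cyclobutanone under buffered conditions that spare the electron-rich arene, the benzyl ether and the silyl ether; the ring carbon bearing the side chain is prochiral, not stereogenic.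

Step 6
Reactants: 9 3-{(R)-[4-(benzyloxy)-3-methoxyphenyl][(tert-butyldimethylsilyl)oxy]methyl}cyclobutan-1-one
Product: 11 (R)-4-{(R)-[4-(benzyloxy)-3-methoxyphenyl][(tert-butyldimethylsilyl)oxy]methyl}dihydrofuran-2(3H)-one, via Criegee adduct 10 (not isolated)
Conditions: Sc(OTf)3 (10 mol %), chiral C2-symmetric N,N'-dioxide ligand (amino-acid-derived bis(2,6-diisopropylanilide), 10 mol %), mCPBA, EtOAc, −20 °C
Reagents that add atoms: 3-chloroperoxybenzoic acid (mCPBA), OOC(=O)c1cccc(Cl)c1
Why: mCPBA adds to the scandium-bound carbonyl of 9 to give the Criegee adduct 10, in which one ring CH2 shifts from carbon to the peroxide oxygen with retention while 3-chlorobenzoate leaves; this is the Baeyer–Villiger oxidation in its known catalytic asymmetric form for 3-substituted cyclobutanones (Sc(OTf)3 with a chiral N,N'-dioxide, trivalent scandium). The five-membered lactone ring arises by ring expansion through this 1,2-shift (oxygen insertion into a ring C–C bond), not by a cyclisation, and the release of four-ring strain drives it. The new stereocentre C4 is defined by which CH2 migrates: shift of the pro-R methylene gives the (4R)-lactone, and this choice is made by the chiral scandium complex, which holds the adduct so that only one ring C–C bond lies antiperiplanar to the O–O bond. The selectivity needed is therefore group selectivity between two diastereotopic CH2 groups; since the carbinol centre lies outside the ring its own bias should be small, so with the matched ligand antipode catalyst control should dominate. Regiochemistry is not an issue because both candidates are primary carbons and give the same constitution, and the strained ketone reacts at −20 °C, where the benzyl ether, the electron-rich arene and the silyl ether should be left alone.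

Step 7
Reactants: 12 [4-(benzyloxy)-3-methoxyphenyl]methanol
Product: 13 1-(benzyloxy)-4-(bromomethyl)-2-methoxybenzene
Conditions: PBr3, Et2O, 0 °C
Reagents that add atoms: phosphorus tribromide, BrP(Br)Br
Why: Alcohol-to-bromide conversion with PBr3: the benzylic alcohol becomes a phosphite ester that bromide displaces, and the labile electron-rich bromide is used at once after a cold aqueous wash; no stereocentre is involved.

Step 8
Reactants: 11 (R)-4-{(R)-[4-(benzyloxy)-3-methoxyphenyl][(tert-butyldimethylsilyl)oxy]methyl}dihydrofuran-2(3H)-one; 13 1-(benzyloxy)-4-(bromomethyl)-2-methoxybenzene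
Product: 15 (3R,4R)-3-[4-(benzyloxy)-3-methoxybenzyl]-4-{(R)-[4-(benzyloxy)-3-methoxyphenyl][(tert-butyldimethylsilyl)oxy]methyl}dihydrofuran-2(3H)-one, via lithium enolate 14 (not isolated)
Conditions: LiN(SiMe3)2, THF, −78 °C; then 13, DMPU, −78 → −30 °C
Reagents that add atoms: none
Why: Alkylation of a lactone lithium enolate (SN2 at a benzylic bromide): the planar enolate 14 is attacked on the face opposite to the bulky C4 substituent, so the new C3 centre should be set trans to C4 (3R) under substrate control, and no leaving group sits beta to the enolate carbon.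

Step 9
Reactants: 15 (3R,4R)-3-[4-(benzyloxy)-3-methoxybenzyl]-4-{(R)-[4-(benzyloxy)-3-methoxyphenyl][(tert-butyldimethylsilyl)oxy]methyl}dihydrofuran-2(3H)-one
Product: 16 (2R,3R)-2-[4-(benzyloxy)-3-methoxybenzyl]-3-{(R)-[4-(benzyloxy)-3-methoxyphenyl][(tert-butyldimethylsilyl)oxy]methyl}butane-1,4-diol
Conditions: LiAlH4, THF, 0 °C; then Na2SO4·10H2O
Reagents that add atoms: none
Why: Hydride reduction of a lactone to a 1,4-diol with LiAlH4; no stereocentre is touched, and the benzyl ethers and the silyl ether are stable to hydride at 0 °C.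

Step 10
Reactants: 16 (2R,3R)-2-[4-(benzyloxy)-3-methoxybenzyl]-3-{(R)-[4-(benzyloxy)-3-methoxyphenyl][(tert-butyldimethylsilyl)oxy]methyl}butane-1,4-diol
Product: 17 (3R,4R)-3-[4-(benzyloxy)-3-methoxybenzyl]-4-{(R)-[4-(benzyloxy)-3-methoxyphenyl][(tert-butyldimethylsilyl)oxy]methyl}tetrahydrofuran
Conditions: PPh3, DIAD, THF, 0 °C → rt
Reagents that add atoms: none
Why: Mitsunobu cyclodehydration: one primary hydroxyl is activated as an oxyphosphonium ion and displaced by the other in a 5-exo-tet closure, which gives the same tetrahydrofuran whichever primary carbon is activated, changes no stereocentre, and cannot involve the silylated benzylic oxygen.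

Step 11
Reactants: 17 (3R,4R)-3-[4-(benzyloxy)-3-methoxybenzyl]-4-{(R)-[4-(benzyloxy)-3-methoxyphenyl][(tert-butyldimethylsilyl)oxy]methyl}tetrahydrofuran
Product: 18 (R)-[4-(benzyloxy)-3-methoxyphenyl]{(3R,4R)-4-[4-(benzyloxy)-3-methoxybenzyl]tetrahydrofuran-3-yl}methanol
Conditions: Bu4NF, THF, 0 °C → rt
Reagents that add atoms: none
Why: Fluoride-induced desilylation driven by the strong Si–F bond; the carbinol C–O bond is not broken, so the (R) configuration is retained, and with both phenols still benzylated no phenoxide is present that could expel the benzylic oxygen.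

Step 12
Reactants: 18 (R)-[4-(benzyloxy)-3-methoxyphenyl]{(3R,4R)-4-[4-(benzyloxy)-3-methoxybenzyl]tetrahydrofuran-3-yl}methanol
Product: 19 (3R,4R)-3-(4-hydroxy-3-methoxybenzyl)-4-[(R)-hydroxy(4-hydroxy-3-methoxyphenyl)methyl]tetrahydrofuran (CNP0234428.1)
Conditions: H2 (1 atm), Pd/C (5 %), EtOAc, rt
Reagents that add atoms: none
Why: Hydrogenolysis of aryl benzyl ethers over Pd/C: the O–CH2Ph bonds of phenol ethers are cleaved rapidly under neutral conditions in an aprotic solvent, whereas the secondary benzylic C–OH bond and the tetrahydrofuran should be left, provided the reaction is stopped once the ethers are consumed.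

Compound list
1 | 4-bromo-2-methoxyphenol | COc1cc(Br)ccc1O | starting material
2 | 1-(benzyloxy)-4-bromo-2-methoxybenzene | COc1cc(Br)ccc1OCc1ccccc1 | intermediate
3 | 3-methylenecyclobutane-1-carbonitrile | C=C1CC(C1)C#N | starting material
4 | [4-(benzyloxy)-3-methoxyphenyl]magnesium bromide (not isolated) | COc1cc([Mg]Br)ccc1OCc1ccccc1 | intermediate
5 | N-bromomagnesio ketimine of ketone 6 (not isolated) | C=C1CC(C1)C(=N[Mg]Br)c1ccc(OCc2ccccc2)c(OC)c1 | intermediate
6 | [4-(benzyloxy)-3-methoxyphenyl](3-methylenecyclobutyl)methanone | C=C1CC(C1)C(=O)c1ccc(OCc2ccccc2)c(OC)c1 | intermediate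
7 | (R)-[4-(benzyloxy)-3-methoxyphenyl](3-methylenecyclobutyl)methanol | C=C1CC(C1)[C@@H](O)c1ccc(OCc2ccccc2)c(OC)c1 | intermediate
8 | tert-butyl{(R)-[4-(benzyloxy)-3-methoxyphenyl](3-methylenecyclobutyl)methoxy}dimethylsilane | C=C1CC(C1)[C@@H](O[Si](C)(C)C(C)(C)C)c1ccc(OCc2ccccc2)c(OC)c1 | intermediate
9 | 3-{(R)-[4-(benzyloxy)-3-methoxyphenyl][(tert-butyldimethylsilyl)oxy]methyl}cyclobutan-1-one | O=C1CC(C1)[C@@H](O[Si](C)(C)C(C)(C)C)c1ccc(OCc2ccccc2)c(OC)c1 | intermediate
10 | Criegee adduct of 9: 1-hydroxy-1-(3-chlorobenzoylperoxy)cyclobutane with the same 3-substituent, either ring diastereomer (not isolated) | OC1(OOC(=O)c2cccc(Cl)c2)CC(C1)[C@@H](O[Si](C)(C)C(C)(C)C)c1ccc(OCc2ccccc2)c(OC)c1 | intermediate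
11 | (R)-4-{(R)-[4-(benzyloxy)-3-methoxyphenyl][(tert-butyldimethylsilyl)oxy]methyl}dihydrofuran-2(3H)-one | O=C1C[C@H](CO1)[C@@H](O[Si](C)(C)C(C)(C)C)c1ccc(OCc2ccccc2)c(OC)c1 | intermediate
12 | [4-(benzyloxy)-3-methoxyphenyl]methanol | COc1cc(CO)ccc1OCc1ccccc1 | starting material
13 | 1-(benzyloxy)-4-(bromomethyl)-2-methoxybenzene | COc1cc(CBr)ccc1OCc1ccccc1 | intermediate
14 | lithium enolate of lactone 11 (not isolated) | [Li]OC1=C[C@H](CO1)[C@@H](O[Si](C)(C)C(C)(C)C)c1ccc(OCc2ccccc2)c(OC)c1 | intermediate
15 | (3R,4R)-3-[4-(benzyloxy)-3-methoxybenzyl]-4-{(R)-[4-(benzyloxy)-3-methoxyphenyl][(tert-butyldimethylsilyl)oxy]methyl}dihydrofuran-2(3H)-one | COc1cc(C[C@H]2C(=O)OC[C@@H]2[C@@H](O[Si](C)(C)C(C)(C)C)c2ccc(OCc3ccccc3)c(OC)c2)ccc1OCc1ccccc1 | intermediate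
16 | (2R,3R)-2-[4-(benzyloxy)-3-methoxybenzyl]-3-{(R)-[4-(benzyloxy)-3-methoxyphenyl][(tert-butyldimethylsilyl)oxy]methyl}butane-1,4-diol | COc1cc(C[C@@H](CO)[C@H](CO)[C@@H](O[Si](C)(C)C(C)(C)C)c2ccc(OCc3ccccc3)c(OC)c2)ccc1OCc1ccccc1 | intermediate
17 | (3R,4R)-3-[4-(benzyloxy)-3-methoxybenzyl]-4-{(R)-[4-(benzyloxy)-3-methoxyphenyl][(tert-butyldimethylsilyl)oxy]methyl}tetrahydrofuran | COc1cc(C[C@H]2COC[C@@H]2[C@@H](O[Si](C)(C)C(C)(C)C)c2ccc(OCc3ccccc3)c(OC)c2)ccc1OCc1ccccc1 | intermediate
18 | (R)-[4-(benzyloxy)-3-methoxyphenyl]{(3R,4R)-4-[4-(benzyloxy)-3-methoxybenzyl]tetrahydrofuran-3-yl}methanol | COc1cc(C[C@H]2COC[C@@H]2[C@@H](O)c2ccc(OCc3ccccc3)c(OC)c2)ccc1OCc1ccccc1 | intermediate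
19 | (3R,4R)-3-(4-hydroxy-3-methoxybenzyl)-4-[(R)-hydroxy(4-hydroxy-3-methoxyphenyl)methyl]tetrahydrofuran | COc1cc(C[C@H]2COC[C@@H]2[C@@H](O)c2ccc(O)c(OC)c2)ccc1O | target

Total step count: 12
Longest linear sequence: 11 steps (steps 1–6 and 8–12, from 1)

Steps most likely to fail

1. Step 6. The discrimination between the two diastereotopic CH2 groups may be weak if catalyst and carbinol centre are mismatched, or the Lewis acid may ionise the benzylic silyl ether. The fallback sets out from 9 and comes back at 11. The ketone is oxidised without any chiral catalyst (mCPBA, NaHCO3, CH2Cl2, 0 °C). Because the carbinol centre is already fixed, the ring expansion should then give 11 together with its C4 epimer, the (4S)-lactone F1, as diastereomers that can be parted by chromatography. Stereocontrol is thus replaced by separation, at the cost of material.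

2. Step 3. The facial selectivity may be poor or turnover slow with this α-branched, electron-rich ketone. The fallback sets out from 6 and comes back at 7 by classical resolution. NaBH4 in MeOH at 0 °C reduces 6 to the racemic carbinol F2. Esterification with (S)-2-methoxy-2-phenylacetic acid (DCC, catalytic DMAP, CH2Cl2) should give two diastereomeric esters, the (R)-carbinol (S)-O-methylmandelate F3 and the (S)-carbinol (S)-O-methylmandelate F4. These are separated by chromatography or crystallisation and assigned by the usual anisotropy model for such esters. Saponification of F3 (LiOH, THF/MeOH/H2O) returns 7.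

3. Step 12. Once a para-phenol is free, the benzylic C–OH bond may be hydrogenolysed as well. The fallback sets out from 17 and comes back at 19, with the order of deprotection reversed so that the carbinol is shielded while hydrogen is present. Compound 17 is hydrogenolysed (H2, Pd/C, EtOAc, rt) to the bisphenol silyl ether F5. The silyl group is then removed with Bu4NF buffered with acetic acid (THF, rt), which keeps the phenols protonated.

Further compounds
F1 | step 6 | (S)-4-{(R)-[4-(benzyloxy)-3-methoxyphenyl][(tert-butyldimethylsilyl)oxy]methyl}dihydrofuran-2(3H)-one | O=C1C[C@@H](CO1)[C@@H](O[Si](C)(C)C(C)(C)C)c1ccc(OCc2ccccc2)c(OC)c1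
F2 | step 3 | racemic [4-(benzyloxy)-3-methoxyphenyl](3-methylenecyclobutyl)methanol | C=C1CC(C1)C(O)c1ccc(OCc2ccccc2)c(OC)c1
F3 | step 3 | (R)-[4-(benzyloxy)-3-methoxyphenyl](3-methylenecyclobutyl)methyl (S)-2-methoxy-2-phenylacetate | C=C1CC(C1)[C@@H](OC(=O)[C@@H](OC)c1ccccc1)c1ccc(OCc2ccccc2)c(OC)c1
F4 | step 3 | (S)-[4-(benzyloxy)-3-methoxyphenyl](3-methylenecyclobutyl)methyl (S)-2-methoxy-2-phenylacetate | C=C1CC(C1)[C@H](OC(=O)[C@@H](OC)c1ccccc1)c1ccc(OCc2ccccc2)c(OC)c1
F5 | step 12 | (3R,4R)-3-(4-hydroxy-3-methoxybenzyl)-4-{(R)-[(tert-butyldimethylsilyl)oxy](4-hydroxy-3-methoxyphenyl)methyl}tetrahydrofuran | COc1cc(C[C@H]2COC[C@@H]2[C@@H](O[Si](C)(C)C(C)(C)C)c2ccc(O)c(OC)c2)ccc1O
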